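We have one choice and two lengths to find, for two flasks that differ in their time.

| setting | spring | autumn |
|---|---|---|
| free monomer | 37 mM | 37 mM |
| pre-initiator | 0.39 mol% | 0.39 mol% |
| time | 1.5 min | 3.0 min |

    free monomer + initiator → living end + monomer in chains (k1 = 21.6 L mol⁻¹ s⁻¹)
    free monomer + living end → monomer in chains + living end, rate k2*[living end]*[free monomer] (k2 = 80.1 L mol⁻¹ s⁻¹)
    pre-initiator ⇌ initiator (K3 = 0.716, k3 = 0.0108 s⁻¹)
    2 living end → dead end (k4 = 118 L mol⁻¹ s⁻¹)
    monomer in chains → over-reaction product (k5 = 9.18 × 10⁻⁶ s⁻¹)

- a doubled species enters its step squared and goes two at a time
- the average divides the monomer in chains by the number of chains begun, living and dead together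
- run time (spring): 1.5 min

1. which of the two ends with the longer chains by the average number of monomer units in a chain (chains begun, living or dead) ("neither" if they lie within 10%) (spring / autumn / neither)
2. average number of monomer units in a chain (chains begun, living or dead) at the end, spring
3. average number of monomer units in a chain (chains begun, living or dead) at the end, autumn

The length is monomer in chains over chains begun, so we reckon each. Initiator has a half-life of 0.87 s against free monomer as charged, far shorter than the 1.1 min forward half-life of pre-initiator, so what drains from pre-initiator soon begins chains. Chains begun, the charge of pre-initiator times the fraction drained by its forward step, come to 0.0897 mM in spring and 0.124 mM in autumn.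

For monomer in chains we need the depth, the logarithm of free monomer charged over free monomer left. Free monomer falls pseudo-first-order on the living ends, so we take the depth as 80.1 L mol⁻¹ s⁻¹ times the time integral of living end.

The first way treats death as a correction. With no death, living ends equal chains begun, and spring's depth reaches a ceiling of 0.375. Death at the mean feed, taken to first order, removes 0.103, which leaves 0.272.

The second way holds the feed at its mean and solves it against death in closed form. The depth is 80.1 L mol⁻¹ s⁻¹ over twice 118 L mol⁻¹ s⁻¹, times the logarithm of the hyperbolic cosine of the root of twice 118 L mol⁻¹ s⁻¹ times chains begun times time. For spring this gives 0.254, below the first way.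

In autumn they part. The ceiling 1.16 less the correction 0.780 leaves 0.380, while the second way gives 0.546. The correction is 67.2% of the ceiling there, against 27.5% in spring. A first-order term of that size in autumn is no small correction, so we distrust the first way there and keep the second for both flasks.

Our lengths are 92.5 for spring and 126 for autumn, so autumn ends longer.

The forecast also says autumn, with 104 (from 98 to 132) for spring and 139 (from 130 to 212) for autumn, on the ground that “Chains begun means cumulative initiation”. Our spring length stands below its number.

The simulation gives autumn, with 102 in spring and 139 in autumn. Spring's monomer in chains, 24.1% of the charge, over our chains begun makes 99.3. The neighbour flask is spring with 1.6 mol% of pre-initiator. Its chains begun are 0.368 mM, and the second way gives a depth of 0.715, so we reckon a length of 51.4. Simulated, that neighbour keeps 47.2% of its free monomer and reaches a length of 54.9.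

The numbers are made up; what happens was integrated by code.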